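**Plan**

- Locants: carbocycle C1 (methacrylate)–C2–C3 (Me, OH)–C4–C5 (OAc)–C6=C7(Me)–C8=C9–C12; lactone C9–O–C10(=O)–C11(C13H2OH)=C12.
- Cuts, in retrosynthetic order: the two ester C–O bonds; C8=C9 (ring-closing Horner–Wadsworth–Emmons); C6=C7 (Still–Gennari); C11=C12 and O–C10 (butenolide); then C12 and C6 are rejoined as the alkene of a cycloheptene.
- Enabling feature: the C1 and C5 oxygens are 1,5-syn about C3, so C1–C5 with C12 and C6 form a cycloheptene (alkene C12=C6) with a cis-1,4-dioxygen pattern. That is the 1,2-dioxene ring of a singlet-oxygen adduct of a cyclohepta-1,3-diene.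
- Forward order: tropone → ketal diene → peroxide-bridged bicycle (temporary ring) → desymmetrised cycloheptenone → C12, C1 and C3 set on the seven-membered ring → ozonolysis opens it → butenolide ring → ten-membered ring closed last at C8=C9 → esters.
- Stereochemistry: C1/C5 cis from suprafacial O2 addition; C5 absolute configuration from a chiral-base Kornblum–DeLaMare opening; C1 by CBS reduction; C3 by epoxidation anti to the two siloxy groups; C6=C7 Z from the Still–Gennari reagent; C8=C9 fixed by the ring.

Key step: step 3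

Assumption: 9-O-acetylcupreidine is taken to remove the bridgehead hydrogen at the carbon that becomes C1; should the hydroxy enone form in the mirror-image sense, the quinine-derived pseudo-enantiomer is used and nothing else changes. Locants C1–C13 in compound names are those defined above.

**Step 1**
Reactants: 1 tropone
Product: 2 cyclohepta-3,5-dien-1-one
Conditions: LiAlH4 (0.3 equiv), Et2O, 0 °C; cold H2O quench, rapid extraction
Reagents that add atoms: none
Why: Conjugate hydride addition to C2 of the troponoid gives the aluminium trienolate, and kinetic α-protonation on cold work-up should deliver the non-conjugated β,γ-dienone (hydride reduction of tropone).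

**Step 2**
Reactants: 2 cyclohepta-3,5-dien-1-one; 3 1,2-bis(trimethylsilyloxy)ethane
Product: 4 1,4-dioxaspiro[4.6]undeca-7,9-diene
Conditions: Me3SiOTf (2 mol %), CH2Cl2, −78 °C; pyridine quench
Reagents that add atoms: none
Why: Silyl-triflate-catalysed ketalisation with the bis-silyl ether runs at −78 °C without enolisation, so the 3,5-diene should not move into conjugation.

**Step 3**
Reactants: 4 1,4-dioxaspiro[4.6]undeca-7,9-diene
Product: 5 meso endoperoxide ketal (bridgeheads C1 and C5, alkene C12=C6, ketal carbon C3)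
Conditions: O2, tetraphenylporphyrin (0.5 mol %), CH2Cl2, white LED, 0 °C
Reagents that add atoms: dioxygen O=O
Why: Energy transfer from the excited porphyrin gives singlet oxygen, which adds to the s-cis diene C1=C12–C6=C5 in a concerted suprafacial (4+2) cycloaddition, the oxygen counterpart of a Diels–Alder reaction and the standard entry to endoperoxides of cyclic 1,3-dienes. The ring closed is the 1,2-dioxene C1–O–O–C5/C12=C6, formed in one step by (4+2) cycloaddition and fused onto the carbocycle as a 6,7-dioxabicyclo[3.2.2]nonene. C1 and C5 are the two new stereocentres; their cis relation is fixed by bonding of both oxygen atoms to one face of the diene, and because the ketal makes the two faces equivalent the product is meso and no facial control is needed. The only selectivity required is cycloaddition over the ene reaction at the C2 and C4 hydrogens, which the ring-locked s-cis diene and the low temperature should secure. The ketal at C3 is a remote spectator.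

**Step 4**
Reactants: 5 meso endoperoxide ketal
Product: 6 (S)-10-hydroxy-1,4-dioxaspiro[4.6]undec-8-en-7-one
Conditions: 9-O-acetylcupreidine (10 mol %), CH2Cl2, 23 °C
Reagents that add atoms: none
Why: Kornblum–DeLaMare rearrangement, in which the amine removes one bridgehead hydrogen with E2-type O–O cleavage to give the C1 ketone and leave the C5 carbinol untouched; the chiral cinchona base chooses between the enantiotopic bridgehead hydrogens of the meso peroxide and so should fix C5 as S.

**Step 5**
Reactants: 6 hydroxy enone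
Product: 7 (S)-10-(tert-butyldimethylsilyloxy)-1,4-dioxaspiro[4.6]undec-8-en-7-one
Conditions: t-BuMe2SiCl, imidazole, DMF, 0 → 23 °C
Reagents that add atoms: tert-butyldimethylsilyl chloride CC(C)(C)[Si](C)(C)Cl
Why: Imidazole-assisted silylation of the secondary alcohol, after which the γ-oxygenated enone can no longer tautomerise to the 1,4-diketone.

**Step 6**
Reactants: 7 silyl ether enone
Product: 8 (S)-10-(tert-butyldimethylsilyloxy)-8-iodo-1,4-dioxaspiro[4.6]undec-8-en-7-one
Conditions: I2, pyridine, CH2Cl2, 0 → 23 °C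
Reagents that add atoms: iodine II
Why: α-Iodination of the enone by pyridine conjugate addition, iodination of the enolate and elimination (Baylis–Hillman-type halogenation), which marks C12 against C6.

**Step 7**
Reactants: 8 iodo enone
Product: 9 (7R,10S)-10-(tert-butyldimethylsilyloxy)-8-iodo-1,4-dioxaspiro[4.6]undec-8-en-7-ol (C1 hydroxyl cis to C5 silyl ether)
Conditions: (S)-2-methyl-CBS-oxazaborolidine (0.5 equiv), BH3·SMe2, THF, −30 °C; MeOH quench
Reagents that add atoms: none
Why: Corey–Bakshi–Shibata reduction, for which 2-halo enones are well suited; with the iodoalkene arm as the large group the (S)-catalyst should deliver hydride to give 1R (C1–OH cis to C5–O), a sense that hydride approach anti to the C5 siloxy group reinforces.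

**Step 8**
Reactants: 9 iodo allylic alcohol
Product: 10 (7R,10S)-10-(tert-butyldimethylsilyloxy)-8-iodo-7-(triisopropylsilyloxy)-1,4-dioxaspiro[4.6]undec-8-ene
Conditions: iPr3SiOTf, 2,6-lutidine, CH2Cl2, −78 → 0 °C
Reagents that add atoms: triisopropylsilyl triflate CC(C)[Si](C(C)C)(C(C)C)OS(=O)(=O)C(F)(F)F
Why: Silyl triflate/hindered base silylation of the hindered allylic alcohol; the triisopropylsilyl group is chosen to outlast the C5 and C3 silyl ethers at the end.

**Step 9**
Reactants: 10 bis-silyl ether ketal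
Product: 11 (3R,6S)-6-(tert-butyldimethylsilyloxy)-4-iodo-3-(triisopropylsilyloxy)cyclohept-4-en-1-one (C3 ketone)
Conditions: pyridinium p-toluenesulfonate, acetone/H2O (10:1), 50 °C
Reagents that add atoms: water O
Why: Mildly acidic hydrolysis of the dioxolane, which both secondary silyl ethers should tolerate.

**Step 10**
Reactants: 11 C3 ketone
Product: 12 (3R,6S)-6-(tert-butyldimethylsilyloxy)-4-iodo-1-methylidene-3-(triisopropylsilyloxy)cyclohept-4-ene
Conditions: Cp2TiMe2, toluene, 70 °C, dark
Reagents that add atoms: dimethyltitanocene C[Ti+2]C.c1cc[cH-]c1.c1cc[cH-]c1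
Why: Petasis methylenation through the thermally generated titanium methylidene, a non-basic olefination that avoids E1cB loss of the two β-siloxy groups.

**Step 11**
Reactants: 12 exocyclic alkene
Product: 13 (3S,5R,8S)-8-(tert-butyldimethylsilyloxy)-6-iodo-5-(triisopropylsilyloxy)-1-oxaspiro[2.6]non-6-ene (epoxide oxygen trans to both siloxy groups)
Conditions: mCPBA, NaHCO3, CH2Cl2, 0 °C
Reagents that add atoms: 3-chloroperoxybenzoic acid OOC(=O)c1cccc(Cl)c1
Why: Prilezhaev epoxidation of the 1,1-disubstituted alkene (the iodinated, doubly allylic-oxygenated ring alkene is deactivated); A1,2 strain with the C12 iodine holds the C1 siloxy group pseudo-axial and the cis C5 siloxy group with it, so both cover one face of C3 and the peracid should deliver oxygen to the other, giving 3S.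

**Step 12**
Reactants: 13 spiro-epoxide
Product: 14 (1S,3R,6S)-6-(tert-butyldimethylsilyloxy)-4-iodo-1-methyl-3-(triisopropylsilyloxy)cyclohept-4-en-1-ol
Conditions: LiBHEt3, THF, 0 °C; H2O
Reagents that add atoms: none
Why: SN2 hydride opening of the epoxide at its CH2 terminus gives the methyl carbinol without touching the C3–O bond or the vinyl iodide.

**Step 13**
Reactants: 14 tertiary alcohol
Product: 15 triethylsilyl ether of 14
Conditions: Et3SiOTf, 2,6-lutidine, CH2Cl2, −78 → 0 °C
Reagents that add atoms: triethylsilyl triflate CC[Si](CC)(CC)OS(=O)(=O)C(F)(F)F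
Why: Silyl triflate silylation is the standard way to cap a tertiary alcohol, which would otherwise form five-membered lactols with both carbonyls released in step 18.

**Step 14**
Reactants: 15 vinyl iodide; 16 (tributylstannyl)methanol
Product: 17 [(3S,5S,7R)-3-(tert-butyldimethylsilyloxy)-5-methyl-5-(triethylsilyloxy)-7-(triisopropylsilyloxy)cyclohept-1-en-1-yl]methanol (C9 alcohol)
Conditions: Pd(PPh3)4 (10 mol %), 1,4-dioxane, 95 °C
Reagents that add atoms: none
Why: Stille coupling of the vinyl iodide with the hydroxymethyl stannane under zerovalent palladium catalysis installs C9 on C12 with the alkene unmoved.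

**Step 15**
Reactants: 18 4-methoxybenzyl alcohol; 19 ethyl 2-(diethoxyphosphoryl)acrylate
Product: 20 ethyl 2-(diethoxyphosphoryl)-3-(4-methoxybenzyloxy)propanoate (racemic)
Conditions: KOtBu (10 mol %), THF, 0 °C
Reagents that add atoms: none
Why: Base-catalysed oxa-Michael addition to the doubly activated acrylate; the stabilised phosphonate anion is protonated by the alcohol, which turns the catalyst over.

**Step 16**
Reactants: 20 phosphono ester
Product: 21 2-(diethoxyphosphoryl)-3-(4-methoxybenzyloxy)propanoic acid (racemic)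
Conditions: LiOH·H2O (1.2 equiv), THF/H2O, 0 → 23 °C; 1 M HCl
Reagents that add atoms: lithium hydroxide [Li+].[OH-]
Why: Saponification of the carboxylic ester, much faster than hydrolysis of the phosphonate esters; any alkoxide expelled from the phosphonate anion re-adds to the acrylate.

**Step 17**
Reactants: 17 C9 alcohol; 21 phosphono acid
Product: 22 C9 ester of 17 with acid 21
Conditions: DCC, DMAP (10 mol %), CH2Cl2, 0 → 23 °C
Reagents that add atoms: none
Why: Steglich esterification of the only free hydroxyl, a primary allylic one.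

**Step 18**
Reactants: 22 cycloheptenylmethyl phosphonoacetate
Product: 23 keto aldehyde (C12 ketone, C6 aldehyde)
Conditions: O3, CH2Cl2, −78 °C, stopped at the first trace of blue; PPh3, −78 → 23 °C
Reagents that add atoms: ozone [O-][O+]=O
Why: Ozonolysis with reductive work-up cleaves the only C=C bond, C12=C6, into a ketone and an aldehyde that differ in kind; the anisyl ring reacts far more slowly than the alkene when ozone is stopped at the end point.

**Step 19**
Reactants: 23 keto aldehyde; 24 ethyl 2-[bis(2,2,2-trifluoroethoxy)phosphoryl]propanoate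
Product: 25 Z-enoate keto phosphonate
Conditions: KN(SiMe3)2, 18-crown-6, THF, −78 °C (anion of 24 pre-formed)
Reagents that add atoms: none
Why: Still–Gennari olefination, in which the electron-poor phosphonate makes oxaphosphetane collapse faster than equilibration and should give the Z-enoate (C5 and C8 cis); the weakly basic anion reacts with the aldehyde only, at a temperature where C5 does not epimerise.

**Step 20**
Reactants: 25 Z-enoate keto phosphonate
Product: 26 butenolide Z-enoate
Conditions: LiCl, iPr2NEt, MeCN, 0 → 23 °C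
Reagents that add atoms: none
Why: Intramolecular Horner–Wadsworth–Emmons reaction under Masamune–Roush conditions closes the butenolide by attack of the phosphonate carbanion on the C12 ketone and irreversible loss of phosphate, which outruns the reversible loss of the β-alkoxide; the mild base should leave C1 next to the ketone intact.

**Step 21**
Reactants: 26 butenolide Z-enoate
Product: 27 2-(triisopropylsilyloxy)furan Z-enoate
Conditions: iPr3SiOTf, Et3N, CH2Cl2, 0 °C
Reagents that add atoms: triisopropylsilyl triflate CC(C)[Si](C(C)C)(C(C)C)OS(=O)(=O)C(F)(F)F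
Why: Soft enolisation of the butenolide gives the aromatic 2-silyloxyfuran, which masks the lactone carbonyl for step 22 and activates C9 for step 23.

**Step 22**
Reactants: 27 silyloxyfuran Z-enoate
Product: 28 silyloxyfuran Z-allylic alcohol (C8 alcohol)
Conditions: iBu2AlH (2.5 equiv), CH2Cl2, −78 °C; aq. potassium sodium tartrate
Reagents that add atoms: none
Why: 1,2-Reduction of the conjugated ester by the aluminium hydride gives the allylic alcohol; the silyloxyfuran has no carbonyl to reduce and the Z geometry is untouched.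

**Step 23**
Reactants: 28 silyloxyfuran Z-allylic alcohol
Product: 30 γ-phosphono butenolide Z-allylic alcohol, via γ-bromobutenolide 29 (not isolated)
Conditions: N-bromosuccinimide (1.0 equiv), THF, −78 °C; then P(OEt)3 (4 equiv), −78 → 23 °C
Reagents that add atoms: N-bromosuccinimide O=C1CCC(=O)N1Br; triethyl phosphite CCOP(OCC)OCC
Why: Electrophilic bromination of the silyloxyfuran at its nucleophilic 5-position (C9) regenerates the butenolide as an acylal-type γ-bromide, which should undergo Michaelis–Arbuzov substitution by the phosphite faster than it meets the hydroxyl, as 3-bromophthalide does.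

**Step 24**
Reactants: 30 γ-phosphono butenolide Z-allylic alcohol
Product: 32 fully protected ten-membered dienyl butenolide, via phosphono enal 31 (not isolated)
Conditions: MnO2, CH2Cl2, 23 °C; filtration; then slow addition to LiCl, DBU, MeCN (final 1 mM), 23 °C
Reagents that add atoms: none
Why: Chemoselective MnO2 oxidation of the allylic alcohol, then intramolecular Horner–Wadsworth–Emmons olefination of the enal by the lactone γ-phosphonate anion (a 2-oxidofuran, as in ylidene-phthalide syntheses) at high dilution should form C8=C9; the ring can hold C7 only cis to C12, which is the E geometry of the target, and the Z alkene keeps the two ends within reach.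

**Step 25**
Reactants: 32 protected macrocycle
Product: 33 C3,C5-diol (C1 triisopropylsilyl ether and C13 4-methoxybenzyl ether kept)
Conditions: HF·pyridine, pyridine, THF, 0 → 23 °C
Reagents that add atoms: none
Why: Buffered fluoride desilylation should cleave the secondary tert-butyldimethylsilyl and the tertiary triethylsilyl ethers but not the more hindered secondary triisopropylsilyl ether at C1.

**Step 26**
Reactants: 33 C3,C5-diol
Product: 34 C5 acetate
Conditions: Ac2O, pyridine, DMAP (cat.), CH2Cl2, 0 °C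
Reagents that add atoms: acetic anhydride CC(=O)OC(C)=O
Why: Nucleophile-catalysed acetylation of the secondary C5 alcohol; the tertiary C3 alcohol does not react under these conditions.

**Step 27**
Reactants: 34 C5 acetate
Product: 35 C1 alcohol
Conditions: Bu4NF, AcOH (1:1), THF, 23 °C
Reagents that add atoms: none
Why: Acetic-acid-buffered fluoride removes the remaining silyl ether without acyl migration or opening of the enol lactone.

**Step 28**
Reactants: 35 C1 alcohol
Product: 36 C13 4-methoxybenzyl ether of the target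
Conditions: methacrylic anhydride, Et3N, DMAP, CH2Cl2, 0 → 23 °C
Reagents that add atoms: methacrylic anhydride CC(=C)C(=O)OC(=O)C(C)=C
Why: DMAP-catalysed acylation of the secondary C1 alcohol; the tertiary C3 hydroxyl stays free and C13 is still protected.

**Step 29**
Reactants: 36 C13 4-methoxybenzyl ether
Product: 37 target, CNP0246543.1
Conditions: DDQ, CH2Cl2/pH 7 phosphate buffer (10:1), 0 °C
Reagents that add atoms: none
Why: Oxidative cleavage of the 4-methoxybenzyl ether by hydride transfer to DDQ and hydrolysis of the oxocarbenium ion, which should leave the esters, the tertiary alcohol and the dienyl lactone alone.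

**Compound list**

1 | tropone (cyclohepta-2,4,6-trien-1-one) | O=C1C=CC=CC=C1 | starting material
2 | cyclohepta-3,5-dien-1-one | O=C1CC=CC=CC1 | intermediate
3 | 1,2-bis(trimethylsilyloxy)ethane | C[Si](C)(C)OCCO[Si](C)(C)C | starting material
4 | 1,4-dioxaspiro[4.6]undeca-7,9-diene | C1=CC=CCC2(C1)OCCO2 | intermediate
5 | meso-(1R,5S)-spiro[6,7-dioxabicyclo[3.2.2]non-8-ene-3,2'-[1,3]dioxolane] | O1O[C@H]2C=C[C@@H]1CC3(C2)OCCO3 | intermediate
6 | (S)-10-hydroxy-1,4-dioxaspiro[4.6]undec-8-en-7-one | O=C1CC2(OCCO2)C[C@H](O)C=C1 | intermediate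
7 | (S)-10-(tert-butyldimethylsilyloxy)-1,4-dioxaspiro[4.6]undec-8-en-7-one | O=C1CC2(OCCO2)C[C@H](O[Si](C)(C)C(C)(C)C)C=C1 | intermediate
8 | (S)-10-(tert-butyldimethylsilyloxy)-8-iodo-1,4-dioxaspiro[4.6]undec-8-en-7-one | O=C1CC2(OCCO2)C[C@H](O[Si](C)(C)C(C)(C)C)C=C1I | intermediate
9 | (7R,10S)-10-(tert-butyldimethylsilyloxy)-8-iodo-1,4-dioxaspiro[4.6]undec-8-en-7-ol | O[C@@H]1CC2(OCCO2)C[C@H](O[Si](C)(C)C(C)(C)C)C=C1I | intermediate
10 | (7R,10S)-10-(tert-butyldimethylsilyloxy)-8-iodo-7-(triisopropylsilyloxy)-1,4-dioxaspiro[4.6]undec-8-ene | CC(C)[Si](C(C)C)(C(C)C)O[C@@H]1CC2(OCCO2)C[C@H](O[Si](C)(C)C(C)(C)C)C=C1I | intermediate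
11 | (3R,6S)-6-(tert-butyldimethylsilyloxy)-4-iodo-3-(triisopropylsilyloxy)cyclohept-4-en-1-one | CC(C)[Si](C(C)C)(C(C)C)O[C@@H]1CC(=O)C[C@H](O[Si](C)(C)C(C)(C)C)C=C1I | intermediate
12 | (3R,6S)-6-(tert-butyldimethylsilyloxy)-4-iodo-1-methylidene-3-(triisopropylsilyloxy)cyclohept-4-ene | CC(C)[Si](C(C)C)(C(C)C)O[C@@H]1CC(=C)C[C@H](O[Si](C)(C)C(C)(C)C)C=C1I | intermediate
13 | (3S,5R,8S)-8-(tert-butyldimethylsilyloxy)-6-iodo-5-(triisopropylsilyloxy)-1-oxaspiro[2.6]non-6-ene | CC(C)[Si](C(C)C)(C(C)C)O[C@@H]1C[C@@]2(OC2)C[C@H](O[Si](C)(C)C(C)(C)C)C=C1I | intermediate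
14 | (1S,3R,6S)-6-(tert-butyldimethylsilyloxy)-4-iodo-1-methyl-3-(triisopropylsilyloxy)cyclohept-4-en-1-ol | CC(C)[Si](C(C)C)(C(C)C)O[C@@H]1C[C@@](C)(O)C[C@H](O[Si](C)(C)C(C)(C)C)C=C1I | intermediate
15 | triethylsilyl ether of 14 (1R,3S,5S in target locants; C12 iodide) | CC(C)[Si](C(C)C)(C(C)C)O[C@@H]1C[C@@](C)(O[Si](CC)(CC)CC)C[C@H](O[Si](C)(C)C(C)(C)C)C=C1I | intermediate
16 | (tributylstannyl)methanol | CCCC[Sn](CCCC)(CCCC)CO | starting material
17 | [(3S,5S,7R)-3-(tert-butyldimethylsilyloxy)-5-methyl-5-(triethylsilyloxy)-7-(triisopropylsilyloxy)cyclohept-1-en-1-yl]methanol | CC(C)[Si](C(C)C)(C(C)C)O[C@@H]1C[C@@](C)(O[Si](CC)(CC)CC)C[C@H](O[Si](C)(C)C(C)(C)C)C=C1CO | intermediate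
18 | 4-methoxybenzyl alcohol | COc1ccc(CO)cc1 | starting material
19 | ethyl 2-(diethoxyphosphoryl)acrylate | C=C(C(=O)OCC)P(=O)(OCC)OCC | starting material
20 | ethyl 2-(diethoxyphosphoryl)-3-(4-methoxybenzyloxy)propanoate (racemic) | CCOC(=O)C(COCc1ccc(OC)cc1)P(=O)(OCC)OCC | intermediate
21 | 2-(diethoxyphosphoryl)-3-(4-methoxybenzyloxy)propanoic acid (racemic) | OC(=O)C(COCc1ccc(OC)cc1)P(=O)(OCC)OCC | intermediate
22 | ester of alcohol 17 (at C9–O) with acid 21; 1R,3S,5S, epimers at the phosphonate carbon | CC(C)[Si](C(C)C)(C(C)C)O[C@@H]1C[C@@](C)(O[Si](CC)(CC)CC)C[C@H](O[Si](C)(C)C(C)(C)C)C=C1COC(=O)C(COCc1ccc(OC)cc1)P(=O)(OCC)OCC | intermediate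
23 | (1R,3S,5S) open-chain keto aldehyde: C6 aldehyde, C5 OTBS, C3 Me/OTES, C1 OTIPS, C12 ketone, C9H2 ester of 21 | CC(C)[Si](C(C)C)(C(C)C)O[C@@H](C(=O)COC(=O)C(COCc1ccc(OC)cc1)P(=O)(OCC)OCC)C[C@@](C)(O[Si](CC)(CC)CC)C[C@H](O[Si](C)(C)C(C)(C)C)C=O | intermediate
24 | ethyl 2-[bis(2,2,2-trifluoroethoxy)phosphoryl]propanoate | CCOC(=O)C(C)P(=O)(OCC(F)(F)F)OCC(F)(F)F | starting material
25 | (1R,3S,5S,6Z) ethyl enoate (C8 ester) of 23, C12 ketone and phosphonoacetate retained | CC(C)[Si](C(C)C)(C(C)C)O[C@@H](C(=O)COC(=O)C(COCc1ccc(OC)cc1)P(=O)(OCC)OCC)C[C@@](C)(O[Si](CC)(CC)CC)C[C@H](O[Si](C)(C)C(C)(C)C)/C=C(C)\C(=O)OCC | intermediate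
26 | (1R,3S,5S,6Z) butenolide enoate: 3-(4-methoxybenzyloxymethyl)furan-2(5H)-one joined at its C4 (= C12) to C1 | CC(C)[Si](C(C)C)(C(C)C)O[C@@H](C1=C(COCc2ccc(OC)cc2)C(=O)OC1)C[C@@](C)(O[Si](CC)(CC)CC)C[C@H](O[Si](C)(C)C(C)(C)C)/C=C(C)\C(=O)OCC | intermediate
27 | 2-(triisopropylsilyloxy)furan derived from 26 (furan H at C9), Z-enoate retained | CC(C)[Si](C(C)C)(C(C)C)O[C@@H](c1coc(O[Si](C(C)C)(C(C)C)C(C)C)c1COCc2ccc(OC)cc2)C[C@@](C)(O[Si](CC)(CC)CC)C[C@H](O[Si](C)(C)C(C)(C)C)/C=C(C)\C(=O)OCC | intermediate
28 | silyloxyfuran (6Z)-allylic alcohol (C8H2OH) | CC(C)[Si](C(C)C)(C(C)C)O[C@@H](c1coc(O[Si](C(C)C)(C(C)C)C(C)C)c1COCc2ccc(OC)cc2)C[C@@](C)(O[Si](CC)(CC)CC)C[C@H](O[Si](C)(C)C(C)(C)C)/C=C(C)\CO | intermediate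
29 | γ-bromobutenolide (Br at C9, epimers), C8 alcohol | CC(C)[Si](C(C)C)(C(C)C)O[C@@H](C1=C(COCc2ccc(OC)cc2)C(=O)OC1Br)C[C@@](C)(O[Si](CC)(CC)CC)C[C@H](O[Si](C)(C)C(C)(C)C)/C=C(C)\CO | intermediate
30 | γ-(diethoxyphosphoryl)butenolide (P at C9, epimers), C8 alcohol | CC(C)[Si](C(C)C)(C(C)C)O[C@@H](C1=C(COCc2ccc(OC)cc2)C(=O)OC1P(=O)(OCC)OCC)C[C@@](C)(O[Si](CC)(CC)CC)C[C@H](O[Si](C)(C)C(C)(C)C)/C=C(C)\CO | intermediate
31 | γ-(diethoxyphosphoryl)butenolide (6Z)-enal (C8 aldehyde) | CC(C)[Si](C(C)C)(C(C)C)O[C@@H](C1=C(COCc2ccc(OC)cc2)C(=O)OC1P(=O)(OCC)OCC)C[C@@](C)(O[Si](CC)(CC)CC)C[C@H](O[Si](C)(C)C(C)(C)C)/C=C(C)\C=O | intermediate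
32 | (1R,3S,5S,6Z,8E) ten-membered dienyl butenolide: C1 OTIPS, C3 OTES, C5 OTBS, C13 O-(4-methoxybenzyl) | CC(C)[Si](C(C)C)(C(C)C)O[C@@H]1C[C@@](C)(O[Si](CC)(CC)CC)C[C@H](O[Si](C)(C)C(C)(C)C)/C=C(C)\C=C2\OC(=O)C(COCc3ccc(OC)cc3)=C21 | intermediate
33 | C3,C5-diol of 32 (C1 OTIPS, C13 O-(4-methoxybenzyl)) | CC(C)[Si](C(C)C)(C(C)C)O[C@@H]1C[C@@](C)(O)C[C@H](O)/C=C(C)\C=C2\OC(=O)C(COCc3ccc(OC)cc3)=C21 | intermediate
34 | C5 acetate of 33 | CC(C)[Si](C(C)C)(C(C)C)O[C@@H]1C[C@@](C)(O)C[C@H](OC(C)=O)/C=C(C)\C=C2\OC(=O)C(COCc3ccc(OC)cc3)=C21 | intermediate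
35 | C1 alcohol (C5 acetate, C3 OH, C13 O-(4-methoxybenzyl)) | O[C@@H]1C[C@@](C)(O)C[C@H](OC(C)=O)/C=C(C)\C=C2\OC(=O)C(COCc3ccc(OC)cc3)=C21 | intermediate
36 | C1 methacrylate, C5 acetate, C13 O-(4-methoxybenzyl) | C=C(C)C(=O)O[C@@H]1C[C@@](C)(O)C[C@H](OC(C)=O)/C=C(C)\C=C2\OC(=O)C(COCc3ccc(OC)cc3)=C21 | intermediate
37 | CNP0246543.1, (1R,3S,5S,6Z,8E) in the locants above | C=C(C)C(=O)O[C@@H]1C[C@@](C)(O)C[C@H](OC(C)=O)/C=C(C)\C=C2\OC(=O)C(CO)=C21 | target

**Step count and risks**

Total step count: 29. Longest linear sequence: 27 (steps 1–14 and 17–29 from tropone; steps 15–16 prepare acid 21).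

Steps most likely to fail:

1. Step 24. What may go wrong: intermolecular olefination (oligomerisation) outrunning closure of the ten-membered ring, or Z-to-E isomerisation of the enal before it closes. The fallback sets out from 28 and returns at 32, and makes C8–C9 first as a single bond under Lewis acid. Alcohol 28 is oxidised with MnO2 to the silyloxyfuran Z-enal F1. Slow addition of the silyloxyfuran Z-enal F1 to BF3·OEt2 in CH2Cl2 at −78 °C (1 mM) should trigger an intramolecular vinylogous Mukaiyama aldol addition to the ten-membered aldol carbinol F2. Mesylation of the ten-membered aldol carbinol F2 (MeSO2Cl, Et3N), then DBU, eliminates by E1cB through the butenolide dienolate to give 32.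

2. Step 23. What may go wrong: capture of the γ-bromide by the free C8 hydroxyl, or sluggish substitution at the hindered acylal carbon. The fallback sets out from 28 and returns at 30, and brings phosphorus in as a nucleophile toward an aldehyde. Compound 28 is oxidised at the furan with dimethyldioxirane (acetone, −78 °C, 1.0 equiv) to the γ-hydroxybutenolide F3. The ring-opened formyl acrylate form of the γ-hydroxybutenolide F3 adds diethyl phosphite (Et3N, Pudovik reaction), and mild acidification relactonises the hydroxy phosphonate to 30, as in the preparation of phthalide phosphonates from 2-formylbenzoic acid.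

3. Step 11. What may go wrong: peracid delivery to the C3 face syn to the siloxy groups (reversed facial selectivity). The fallback sets out from 11 and returns at 14, and inverts the order of events at C3. Methyl is added as a nucleophile (MeMgBr, CeCl3, THF, −78 °C) to ketone 11; attack on the face the peracid would have used then places carbon there and oxygen anti to the siloxy groups. This path passes through no compound outside the list (F0), and steps 10–12 are skipped.

**Further compounds**

F1 | step 24 | silyloxyfuran (6Z)-enal from 28 | CC(C)[Si](C(C)C)(C(C)C)O[C@@H](c1coc(O[Si](C(C)C)(C(C)C)C(C)C)c1COCc2ccc(OC)cc2)C[C@@](C)(O[Si](CC)(CC)CC)C[C@H](O[Si](C)(C)C(C)(C)C)/C=C(C)\C=O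
F2 | step 24 | ten-membered aldol carbinol (C8 OH, C9 H butenolide, epimers at C8 and C9) | CC(C)[Si](C(C)C)(C(C)C)O[C@@H]1C[C@@](C)(O[Si](CC)(CC)CC)C[C@H](O[Si](C)(C)C(C)(C)C)/C=C(C)\C(O)C2OC(=O)C(COCc3ccc(OC)cc3)=C21
F3 | step 23 | γ-hydroxybutenolide (OH at C9, epimers), C8 alcohol | CC(C)[Si](C(C)C)(C(C)C)O[C@@H](C1=C(COCc2ccc(OC)cc2)C(=O)OC1O)C[C@@](C)(O[Si](CC)(CC)CC)C[C@H](O[Si](C)(C)C(C)(C)C)/C=C(C)\CO
F0 | step 11 | none | none
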